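1. Numbering: carotenoid numbers are used. Unprimed numbers cover the half with the 3,5,6-triol ring (C1 = CMe2, C5 = C(OH)CH3, C6 = C(OH)-chain). Primed numbers cover the half with the ε ring (C4'=C5', C6'-H).
2. Enabling feature: C11'=C12'–C13'(CH3)=C14' is an E,E-1,3-diene. Its outer carbons C11' and C14' carry the two polyenyl arms and its inner carbons carry only H and CH3. This is the protonolysis pattern of a 2,5-dialkenyl-3-methyltitanacyclopentadiene, so both halves are raised to the alkyne oxidation level.
3. Cuts: first C12'–C13' (C16 terminal dienyne C11'≡C12'H plus C24 methyl-capped pentaenyne CH3–C13'≡C14'). Then C11=C12 (HWE) and C6–C7 (acetylide addition) in the C24 half. Then C11'≡C12' (C1 homologation), C7'=C8' (HWE) and C6'–C7' (methylenation) in the C16 half.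
4. Forward: both six-membered rings come ready-made in ketoisophorone and each chain grows outwards from its ring. The halves meet in a temporary five-membered ring (Ti, C11', C12', C13', C14') that is cleaved by protonolysis in the same flask, and fluoride then removes all silyl groups.
5. Stereochemistry: C3 and C3' come from enantiomeric Ru transfer-hydrogenation catalysts acting on the same diketone. C6 (axial acetylide attack) and C6' (hydroboration) are set by shielding from the axial C1/C1' methyl group. C4/C5 come from 3-OH-directed epoxidation, with C5–O kept in the hydride opening. All chain double bonds are E, from preset building blocks, Wittig/HWE reactions, trans-hydroalumination and the syn-carbometalation of the key step.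

Key step: step 21

Assumption: the Ru/TsDPEN catalysts are taken to follow the usual aryl/alkenyl ketone model on ketoisophorone. If the sense were opposite, the two ligand enantiomers would change places between steps 2 and 13. All polyene steps are run under argon in the dark.

Step 1
Reactants: 1 (E)-3-methylpent-2-en-4-yn-1-ol
Product: 2 (E)-5-(tert-butyldimethylsilyloxy)-3-methylpent-3-en-1-yne
Conditions: t-BuMe2SiCl, imidazole, CH2Cl2, 0 °C to rt
Reagents that add atoms: tert-butyldimethylsilyl chloride, CC(C)(C)[Si](C)(C)Cl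
Why: Standard silylation of a primary alcohol, which masks the C11 oxygen so that it cannot direct the later epoxidation, while the preset E geometry of C9=C10 is untouched.

Step 2
Reactants: 3 ketoisophorone (2,6,6-trimethylcyclohex-2-ene-1,4-dione)
Product: 4 (4S)-4-hydroxy-2,6,6-trimethylcyclohex-2-en-1-one
Conditions: RuCl(p-cymene)[(S,S)-TsDPEN] (0.5 mol %), KOH (cat.), i-PrOH, rt
Reagents that add atoms: none
Why: Noyori–Ikariya asymmetric transfer hydrogenation reduces only the unhindered C4 carbonyl (the other one lies between the quaternary carbon and the methyl-bearing alkene carbon), and with the alkenyl side in the place of the aryl group of the usual model the (S,S)-ligand should set the S carbinol centre, which becomes C3.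

Step 3
Reactants: 2 (E)-5-(tert-butyldimethylsilyloxy)-3-methylpent-3-en-1-yne; 4 (4S)-4-hydroxy-2,6,6-trimethylcyclohex-2-en-1-one
Product: 8 (1S,4S)-4-[(3E)-5-(tert-butyldimethylsilyloxy)-3-methylpent-3-en-1-ynyl]-3,5,5-trimethyl-4-(trimethylsilyloxy)cyclohex-2-en-1-ol, via lithium acetylide 5 (not isolated), via dilithium dialkoxide 6 (not isolated), via bis(trimethylsilyl) ether 7 (not isolated)
Conditions: 2 (2.2 equiv), n-BuLi (2.2 equiv), THF, −78 °C; 4, −78 to 0 °C; Me3SiCl, 0 °C to rt; crude 7, K2CO3 (cat.), MeOH, 0 °C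
Reagents that add atoms: chlorotrimethylsilane, C[Si](C)(C)Cl; n-butyllithium, [Li]CCCC (lithium of 5 and 6 only)
Why: 1,2-Addition of a lithium acetylide to a hindered enone, in which the 3-oxygen stays pseudo-equatorial (a pseudo-axial one would clash with the syn-axial C1 methyl), so the axial C1 methyl shields one face and the slim nucleophile enters axially from the other, cis to the 3-oxygen, which sets C6 (6-O trans to 3-O); silylation of both alkoxides and selective methanolysis of the unhindered secondary silyl ether leave the 3-OH as the only free hydroxyl.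

Step 4
Reactants: 8 (1S,4S)-alkynyl cyclohexenol with 6-OSiMe3
Product: 9 4,5-epoxide of 8 (carotenoid 3S,4S,5S,6R; epoxide oxygen on the face of the 3-OH and of the alkynyl chain)
Conditions: VO(acac)2 (2 mol %), t-BuOOH (decane), CH2Cl2, 0 °C to rt
Reagents that add atoms: tert-butyl hydroperoxide, CC(C)(C)OO
Why: Vanadium-catalysed hydroxyl-directed epoxidation of a cyclic allylic alcohol, in which the only free OH (C3) binds the metal and delivers oxygen to its own face of C4=C5, the 6-OSiMe3 group blocks the other face and the enyne alkene has no free directing group, which sets C4 and C5.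

Step 5
Reactants: 9 silylated epoxy alcohol
Product: 10 epoxy triol (9 without its two silyl groups; 3S,4S,5S,6R)
Conditions: Bu4NF, AcOH (1:1), THF, 0 °C to rt
Reagents that add atoms: none
Why: Fluoride desilylation, buffered with acetic acid so that no free 6-alkoxide can attack the neighbouring epoxide (Payne rearrangement).

Step 6
Reactants: 10 epoxy triol
Product: 11 (1S,2S,4S)-1-[(1E,3E)-5-hydroxy-3-methylpenta-1,3-dienyl]-2,6,6-trimethylcyclohexane-1,2,4-triol
Conditions: LiAlH4 (excess), THF, 0 °C to reflux; aq. work-up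
Reagents that add atoms: none
Why: Hydroxyl-directed trans-hydroalumination of the propargylic alcohol gives E-C7=C8, and SN2 hydride opening of the trisubstituted epoxide occurs at its only accessible carbon C4 (hydride can come from the 6-O-aluminate on the face opposite to the epoxide oxygen), so the C5–O bond and the C5 configuration are kept and the 3,5-cis/5,6-trans triol results.

Step 7
Reactants: 11 tetraol
Product: 12 (2E,4E)-3-methyl-5-[(1S,2S,4S)-1,2,4-trihydroxy-2,6,6-trimethylcyclohexyl]penta-2,4-dienal
Conditions: MnO2 (activated, excess), acetone, rt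
Reagents that add atoms: none
Why: MnO2 oxidation is selective for the primary dienylic alcohol, because the 3-OH is not allylic and the other two hydroxyls are tertiary.

Step 8
Reactants: 12 triol dienal
Product: 13 tris(trimethylsilyl) ether of 12
Conditions: 1-(trimethylsilyl)imidazole (excess), CH2Cl2, 40 °C
Reagents that add atoms: 1-(trimethylsilyl)imidazole, C[Si](C)(C)n1ccnc1
Why: Neutral persilylation with the strongest hydroxyl-silylating agent covers the two hindered tertiary alcohols as well, and the electron-poor dienal protects the tertiary allylic C6–O bond against ionisation.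

Step 9
Reactants: 14 but-2-ynal; 15 (triphenylphosphoranylidene)acetaldehyde; 16 ethyl 2-(triphenylphosphoranylidene)propanoate
Product: 18 ethyl (2E,4E)-2-methylocta-2,4-dien-6-ynoate, via (E)-hex-2-en-4-ynal 17 (not isolated)
Conditions: 15 (1.0 equiv), CH2Cl2, 0 °C to rt; then 16, rt
Reagents that add atoms: none
Why: Two consecutive Wittig olefinations with stabilised ylides are each E-selective, and the ynal is more electrophilic than the enynal formed from it, so the first ylide reacts only once.

Step 10
Reactants: 18 dienynoate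
Product: 19 (2E,4E)-2-methylocta-2,4-dien-6-yn-1-ol
Conditions: i-Bu2AlH (2.2 equiv), CH2Cl2, −78 °C
Reagents that add atoms: none
Why: 1,2-Reduction of a conjugated ester with i-Bu2AlH leaves the diene and the alkyne untouched at low temperature.

Step 11
Reactants: 19 dienynol
Product: 21 diethyl [(2E,4E)-2-methylocta-2,4-dien-6-ynyl]phosphonate, via dienynyl bromide 20 (not isolated)
Conditions: PBr3, Et2O, −10 °C; crude 20, P(OEt)3, 90 °C
Reagents that add atoms: phosphorus tribromide, BrP(Br)Br (bromine of 20 only); triethyl phosphite, CCOP(OCC)OCC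
Why: SN2 bromination of the primary allylic alcohol is followed by a Michaelis–Arbuzov reaction, telescoped because the dienylic bromide is labile.

Step 12
Reactants: 13 tris-silylated C15 dienal; 21 C9 phosphonate
Product: 23 C24 methyl-capped pentaenyne (CH3–C13'≡C14' terminus; all-E; 3S,5S,6S; three OSiMe3 groups), via sodium phosphonate carbanion 22 (not isolated)
Conditions: 21, NaN(SiMe3)2, THF, −78 °C; 13, −78 to 0 °C
Reagents that add atoms: sodium bis(trimethylsilyl)amide, C[Si](C)(C)[N-][Si](C)(C)C.[Na+] (sodium of 22 only)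
Why: Horner–Wadsworth–Emmons olefination of an enal with an allylic phosphonate anion is E-selective at the new C11=C12 bond and basic enough to spare the silyl ethers and the tertiary allylic C6–O bond.

Step 13
Reactants: 3 ketoisophorone
Product: 24 (4R)-4-hydroxy-2,6,6-trimethylcyclohex-2-en-1-one
Conditions: RuCl(p-cymene)[(R,R)-TsDPEN] (0.5 mol %), KOH (cat.), i-PrOH, rt
Reagents that add atoms: none
Why: The same Noyori–Ikariya transfer hydrogenation with the enantiomeric ligand should set the R carbinol centre, which becomes C3'.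

Step 14
Reactants: 24 (4R)-hydroxy enone
Product: 25 (4R)-4-(tert-butyldimethylsilyloxy)-2,6,6-trimethylcyclohex-2-en-1-one
Conditions: t-BuMe2SiCl, imidazole, DMF, rt
Reagents that add atoms: tert-butyldimethylsilyl chloride, CC(C)(C)[Si](C)(C)Cl
Why: Standard silylation gives a group that survives ylide, borane, oxidant, hydride and the titanium reagent.

Step 15
Reactants: 25 silyloxy enone
Product: 26 tert-butyldimethyl{[(1R)-3,5,5-trimethyl-4-methylidenecyclohex-2-en-1-yl]oxy}silane
Conditions: Ph3PCH3Br, KOt-Bu, THF, 0 °C; 25, rt to reflux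
Reagents that add atoms: methyltriphenylphosphonium bromide, C[P+](c1ccccc1)(c1ccccc1)c1ccccc1.[Br-]
Why: Wittig methylenation with the smallest ylide (pre-formed, no excess base) reaches the hindered non-enolisable carbonyl in a 1,2-sense and brings in C7'.

Step 16
Reactants: 26 exocyclic diene
Product: 28 [(1R,4R)-4-(tert-butyldimethylsilyloxy)-2,6,6-trimethylcyclohex-2-en-1-yl]methanol, via B-alkyl-9-BBN 27 (not isolated)
Conditions: 9-BBN, THF, 0 °C to rt; NaOH, H2O2, 0 °C
Reagents that add atoms: 9-borabicyclo[3.3.1]nonane, B1C2CCCC1CCC2 (boron unit of 27 only); hydrogen peroxide, OO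
Why: In this hydroboration–oxidation, 9-BBN adds only to the exocyclic 1,1-disubstituted double bond with boron at the CH2 terminus and from the face opposite to the axial C1' methyl (the OSi group stays pseudo-equatorial), so H reaches C6' cis to the 3'-oxygen and the CH2OH arm ends up trans to it (6'R).

Step 17
Reactants: 28 primary alcohol
Product: 29 (1R,4R)-4-(tert-butyldimethylsilyloxy)-2,6,6-trimethylcyclohex-2-ene-1-carbaldehyde
Conditions: Dess–Martin periodinane, NaHCO3, CH2Cl2, 0 °C; used crude
Reagents that add atoms: none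
Why: Buffered Dess–Martin oxidation is near-neutral, so the β,γ-unsaturated aldehyde should neither epimerise at C6' nor move its double bond into conjugation.

Step 18
Reactants: 29 aldehyde; 30 diethyl [(E)-3-cyano-2-methylprop-2-enyl]phosphonate
Product: 32 (2E,4E)-5-[(1R,4R)-4-(tert-butyldimethylsilyloxy)-2,6,6-trimethylcyclohex-2-en-1-yl]-3-methylpenta-2,4-dienenitrile, via sodium phosphonate carbanion 31 (not isolated)
Conditions: 30, NaN(SiMe3)2, THF, −78 °C; 29, −78 to 0 °C; chromatography
Reagents that add atoms: sodium bis(trimethylsilyl)amide, C[Si](C)(C)[N-][Si](C)(C)C.[Na+] (sodium of 31 only)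
Why: Horner–Wadsworth–Emmons olefination with the allylic cyanophosphonate anion is E-selective at the new C7'=C8' bond, the pre-formed anion at low temperature should leave the doubly allylic C6'–H alone, and any 9'Z isomer is removed by chromatography.

Step 19
Reactants: 32 C15 nitrile
Product: 34 (2E,4E)-5-[(1R,4R)-4-(tert-butyldimethylsilyloxy)-2,6,6-trimethylcyclohex-2-en-1-yl]-3-methylpenta-2,4-dienal, via aluminium aldiminate 33 (not isolated)
Conditions: i-Bu2AlH (1.2 equiv), toluene, −78 °C; wet SiO2, 0 °C
Reagents that add atoms: water, O; diisobutylaluminium hydride, CC(C)C[AlH]CC(C)C (aluminium unit of 33 only)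
Why: Partial reduction of a conjugated nitrile with i-Bu2AlH stops at the aluminium aldiminate, and mild hydrolysis releases the dienal without touching the allylic silyl ether.

Step 20
Reactants: 34 C15 dienal
Product: 35 tert-butyldimethyl{[(1R,4R)-3,5,5-trimethyl-4-[(1E,3E)-3-methylhexa-1,3-dien-5-ynyl]cyclohex-2-en-1-yl]oxy}silane (C16 terminal dienyne)
Conditions: Me3SiCHN2, LiN(i-Pr)2, THF, −78 °C; 34, −78 °C to rt
Reagents that add atoms: (trimethylsilyl)diazomethane, C[Si](C)(C)C=[N+]=[N-]
Why: In this Colvin rearrangement (Seyferth–Gilbert-type homologation), addition of lithiated Me3SiCHN2, loss of Me3SiOLi and N2 and a 1,2-H shift of the alkylidene carbene give the terminal alkyne C11'≡C12'H under methanol-free conditions that suit an enal.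

Step 21
Reactants: 23 C24 methyl-capped pentaenyne; 35 C16 terminal dienyne
Product: 38 3,5,6-tris-O-trimethylsilyl-3'-O-tert-butyldimethylsilyl ether of the target (all-E nonaene), via titanacyclopropene 36 (not isolated), via titanacyclopentadiene 37 (not isolated)
Conditions: 23, Ti(Oi-Pr)4 (1.2 equiv), c-C5H9MgCl (2.4 equiv), toluene/Et2O, −78 to −35 °C; 35 (1.3 equiv), −78 to −30 °C; H2O, −30 °C to rt
Reagents that add atoms: titanium tetraisopropoxide, CC(C)O[Ti](OC(C)C)(OC(C)C)OC(C)C (Ti(Oi-Pr)2 unit of 36 and 37 only; 38 gains only hydrogen)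
Why: Proposed new method: Ti(Oi-Pr)4 and two equivalents of c-C5H9MgCl give a Kulinkovich-type divalent titanium–cyclopentene complex that passes its metal to the C13'≡C14' triple bond of 23 (titanacyclopropene 36), the terminal alkyne of 35 then inserts into the Ti–C13' bond to give titanacyclopentadiene 37, and water cleaves both Ti–C(sp2) bonds with retention to release the C11'=C12'–C13'=C14' diene of 38. The closest known reaction type is the titanium-alkoxide-mediated reductive cross-coupling of a methyl-capped internal alkyne with a terminal alkyne to a trisubstituted E,E-1,3-diene, which has not been shown for two alkynes that are each conjugated to a polyene chain. The only ring closed is the temporary five-membered metallacycle (Ti, C11', C12', C13', C14'), formed by ring expansion of the three-membered metallacycle through syn-carbometalation, and it is opened again in the same flask. No stereocentre is formed, but the cis arrangement of titanium and the new C–C bond on each ring double bond becomes, on protonolysis, the E geometry at both C11'=C12' and C13'=C14'. Regioselectivity is needed twice and the substrates secure it: in 36 the bond forms at the carbon that bears the small CH3 while the pentaenyl-substituted C14' stays on titanium, and 35 reacts at its unsubstituted terminus C12' so that the dienyl-bearing C11' ends up next to titanium. Cross- over homo-coupling follows from the order of addition (the internal alkyne is complexed first and does not dimerise at low temperature), chemoselectivity follows from the much stronger binding of divalent titanium to alkynes than to conjugated alkenes, and all four hydroxyls are silylated so that the acetylenic C–H of 35 is the only acidic proton, kept harmless by the low temperature.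

Step 22
Reactants: 38 tetrasilyl ether
Product: 39 (3S,5S,6S,3'R,6'R)-5,6-dihydro-β,ε-carotene-3,5,6,3'-tetrol (target)
Conditions: Bu4NF (excess), THF, 0 °C to rt
Reagents that add atoms: none
Why: Global fluoride desilylation under non-acidic conditions spares the acid-labile tertiary allylic 6-OH, the allylic 3'-OH and the polyene, and touches no stereocentre.

Compound list
1 | (E)-3-methylpent-2-en-4-yn-1-ol | C#C/C(C)=C/CO | starting material
2 | (E)-5-(tert-butyldimethylsilyloxy)-3-methylpent-3-en-1-yne | C#C/C(C)=C/CO[Si](C)(C)C(C)(C)C | intermediate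
3 | ketoisophorone | CC1=CC(=O)CC(C)(C)C1=O | starting material
4 | (4S)-4-hydroxy-2,6,6-trimethylcyclohex-2-en-1-one | CC1=C[C@@H](O)CC(C)(C)C1=O | intermediate
5 | lithium acetylide of 2 | [Li]C#C/C(C)=C/CO[Si](C)(C)C(C)(C)C | intermediate
6 | dilithium 3,6-dialkoxide of the adduct | CC(C)(C)[Si](C)(C)OC/C=C(C)/C#C[C@]1(O[Li])C(C)(C)C[C@H](O[Li])C=C1C | intermediate
7 | 3,6-bis(trimethylsilyl) ether of the adduct | CC(C)(C)[Si](C)(C)OC/C=C(C)/C#C[C@]1(O[Si](C)(C)C)C(C)(C)C[C@H](O[Si](C)(C)C)C=C1C | intermediate
8 | (1S,4S)-4-[(3E)-5-(tert-butyldimethylsilyloxy)-3-methylpent-3-en-1-ynyl]-3,5,5-trimethyl-4-(trimethylsilyloxy)cyclohex-2-en-1-ol | CC(C)(C)[Si](C)(C)OC/C=C(C)/C#C[C@]1(O[Si](C)(C)C)C(C)(C)C[C@H](O)C=C1C | intermediate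
9 | 4,5-epoxide of 8 (3S,4S,5S,6R; epoxide O, 3-OH and alkynyl chain on one face, 5-CH3 and 6-OSiMe3 on the other) | CC(C)(C)[Si](C)(C)OC/C=C(C)/C#C[C@]1(O[Si](C)(C)C)C(C)(C)C[C@H](O)[C@@H]2O[C@]12C | intermediate
10 | epoxy triol (3S,4S,5S,6R) | OC/C=C(C)/C#C[C@]1(O)C(C)(C)C[C@H](O)[C@@H]2O[C@]12C | intermediate
11 | (1S,2S,4S)-1-[(1E,3E)-5-hydroxy-3-methylpenta-1,3-dienyl]-2,6,6-trimethylcyclohexane-1,2,4-triol | OC/C=C(C)/C=C/[C@]1(O)C(C)(C)C[C@H](O)C[C@]1(C)O | intermediate
12 | (2E,4E)-3-methyl-5-[(1S,2S,4S)-1,2,4-trihydroxy-2,6,6-trimethylcyclohexyl]penta-2,4-dienal | O=C/C=C(C)/C=C/[C@]1(O)C(C)(C)C[C@H](O)C[C@]1(C)O | intermediate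
13 | tris(trimethylsilyl) ether of 12 | O=C/C=C(C)/C=C/[C@]1(O[Si](C)(C)C)C(C)(C)C[C@H](O[Si](C)(C)C)C[C@]1(C)O[Si](C)(C)C | intermediate
14 | but-2-ynal | CC#CC=O | starting material
15 | (triphenylphosphoranylidene)acetaldehyde | O=CC=P(c1ccccc1)(c1ccccc1)c1ccccc1 | starting material
16 | ethyl 2-(triphenylphosphoranylidene)propanoate | CCOC(=O)C(C)=P(c1ccccc1)(c1ccccc1)c1ccccc1 | starting material
17 | (E)-hex-2-en-4-ynal | CC#C/C=C/C=O | intermediate
18 | ethyl (2E,4E)-2-methylocta-2,4-dien-6-ynoate | CC#C/C=C/C=C(C)/C(=O)OCC | intermediate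
19 | (2E,4E)-2-methylocta-2,4-dien-6-yn-1-ol | CC#C/C=C/C=C(C)/CO | intermediate
20 | (2E,4E)-1-bromo-2-methylocta-2,4-dien-6-yne | CC#C/C=C/C=C(C)/CBr | intermediate
21 | diethyl [(2E,4E)-2-methylocta-2,4-dien-6-ynyl]phosphonate | CC#C/C=C/C=C(C)/CP(=O)(OCC)OCC | intermediate
22 | sodium carbanion of 21 | [Na+].CC#C/C=C/C=C(C)/[CH-]P(=O)(OCC)OCC | intermediate
23 | C24 methyl-capped all-E pentaenyne, 3,5,6-tris(trimethylsilyl) ether (3S,5S,6S) | CC#C/C=C/C=C(C)/C=C/C=C(C)/C=C/[C@]1(O[Si](C)(C)C)C(C)(C)C[C@H](O[Si](C)(C)C)C[C@]1(C)O[Si](C)(C)C | intermediate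
24 | (4R)-4-hydroxy-2,6,6-trimethylcyclohex-2-en-1-one | CC1=C[C@H](O)CC(C)(C)C1=O | intermediate
25 | (4R)-4-(tert-butyldimethylsilyloxy)-2,6,6-trimethylcyclohex-2-en-1-one | CC1=C[C@H](O[Si](C)(C)C(C)(C)C)CC(C)(C)C1=O | intermediate
26 | tert-butyldimethyl{[(1R)-3,5,5-trimethyl-4-methylidenecyclohex-2-en-1-yl]oxy}silane | CC1=C[C@H](O[Si](C)(C)C(C)(C)C)CC(C)(C)C1=C | intermediate
27 | B-{[(1R,4R)-4-(tert-butyldimethylsilyloxy)-2,6,6-trimethylcyclohex-2-en-1-yl]methyl}-9-BBN | CC1=C[C@H](O[Si](C)(C)C(C)(C)C)CC(C)(C)[C@H]1CB1C2CCCC1CCC2 | intermediate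
28 | [(1R,4R)-4-(tert-butyldimethylsilyloxy)-2,6,6-trimethylcyclohex-2-en-1-yl]methanol | CC1=C[C@H](O[Si](C)(C)C(C)(C)C)CC(C)(C)[C@H]1CO | intermediate
29 | (1R,4R)-4-(tert-butyldimethylsilyloxy)-2,6,6-trimethylcyclohex-2-ene-1-carbaldehyde | CC1=C[C@H](O[Si](C)(C)C(C)(C)C)CC(C)(C)[C@H]1C=O | intermediate
30 | diethyl [(E)-3-cyano-2-methylprop-2-enyl]phosphonate | CCOP(=O)(C/C(C)=C/C#N)OCC | starting material
31 | sodium carbanion of 30 | [Na+].CCOP(=O)([CH-]/C(C)=C/C#N)OCC | intermediate
32 | (2E,4E)-5-[(1R,4R)-4-(tert-butyldimethylsilyloxy)-2,6,6-trimethylcyclohex-2-en-1-yl]-3-methylpenta-2,4-dienenitrile | CC1=C[C@H](O[Si](C)(C)C(C)(C)C)CC(C)(C)[C@H]1/C=C/C(C)=C/C#N | intermediate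
33 | N-(diisobutylaluminio)aldimine of 34 | CC1=C[C@H](O[Si](C)(C)C(C)(C)C)CC(C)(C)[C@H]1/C=C/C(C)=C/C=N[Al](CC(C)C)CC(C)C | intermediate
34 | (2E,4E)-5-[(1R,4R)-4-(tert-butyldimethylsilyloxy)-2,6,6-trimethylcyclohex-2-en-1-yl]-3-methylpenta-2,4-dienal | CC1=C[C@H](O[Si](C)(C)C(C)(C)C)CC(C)(C)[C@H]1/C=C/C(C)=C/C=O | intermediate
35 | C16 terminal dienyne (3'R,6'R; 3'-OSiMe2t-Bu) | CC1=C[C@H](O[Si](C)(C)C(C)(C)C)CC(C)(C)[C@H]1/C=C/C(C)=C/C#C | intermediate
36 | titanacyclopropene of 23 (Ti(Oi-Pr)2 on C13' and C14') | CC1=C(/C=C/C=C(C)/C=C/C=C(C)/C=C/[C@]2(O[Si](C)(C)C)C(C)(C)C[C@H](O[Si](C)(C)C)C[C@]2(C)O[Si](C)(C)C)[Ti]1(OC(C)C)OC(C)C | intermediate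
37 | titanacyclopentadiene (ring Ti, C11', C12', C13', C14') | CC1=C[C@H](O[Si](C)(C)C(C)(C)C)CC(C)(C)[C@H]1/C=C/C(C)=C/C2=CC(C)=C(/C=C/C=C(C)/C=C/C=C(C)/C=C/[C@]3(O[Si](C)(C)C)C(C)(C)C[C@H](O[Si](C)(C)C)C[C@]3(C)O[Si](C)(C)C)[Ti]2(OC(C)C)OC(C)C | intermediate
38 | tetrasilyl ether of the target | CC1=C[C@H](O[Si](C)(C)C(C)(C)C)CC(C)(C)[C@H]1/C=C/C(C)=C/C=C/C(C)=C/C=C/C=C(C)/C=C/C=C(C)/C=C/[C@]1(O[Si](C)(C)C)C(C)(C)C[C@H](O[Si](C)(C)C)C[C@]1(C)O[Si](C)(C)C | intermediate
39 | (3S,5S,6S,3'R,6'R)-5,6-dihydro-β,ε-carotene-3,5,6,3'-tetrol | CC1=C[C@H](O)CC(C)(C)[C@H]1/C=C/C(C)=C/C=C/C(C)=C/C=C/C=C(C)/C=C/C=C(C)/C=C/[C@]1(O)C(C)(C)C[C@H](O)C[C@]1(C)O | target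

Total step count: 22. Longest linear sequence: 10 steps from ketoisophorone (steps 2–8, 12, 21, 22; the ε branch, steps 13–22, is equally long).

Steps most likely to fail

Step 21. What may go wrong:
- proton transfer from the terminal alkyne to the titanacyclopropene
- binding of divalent titanium to the polyene
- loss of regiocontrol in the insertion
- homo-coupling

The fallback is a Stille coupling at the same bond. It sets out from 35 and 23 and comes back at 38.
- Hydrostannation of 35 (Bu3SnH, PdCl2(PPh3)2, THF, 0 °C) would give the (E)-trienylstannane F1.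
- Hydrozirconation of 23 with Cp2Zr(H)Cl (zirconium at the methyl-bearing carbon), then iodinolysis with N-iodosuccinimide, would give the (E)-alkenyl iodide F2.
- Pd2(dba)3/AsPh3 in N-methylpyrrolidone at rt (neutral conditions that spare the silyl ethers) would join the two to 38.

Step 6. What may go wrong:
- migration of the epoxide towards the freed 6-alkoxide (Payne rearrangement), followed by SN2' hydride attack on the resulting propargylic epoxide to an allene
- sluggish epoxide opening

The fallback opens the epoxide while O6 is still masked. It sets out from 9 and comes back at 11.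
- LiEt3BH in THF would open 9 at C4 to the silylated alkynyl diol F3.
- Bu4NF would then give the alkynyl tetraol F4.
- NaAlH2(OCH2CH2OMe)2 in THF would reduce the propargylic alcohol to 11.

Step 18. What may go wrong:
- epimerisation at C6', or shift of the ring double bond into conjugation, in the β,γ-unsaturated aldehyde under the basic conditions
- erosion of the 9' geometry through the allyl anion

The fallback reverses the polarity in a Julia–Kocienski olefination, so no epimerisable aldehyde is needed. It sets out from 28 and comes back at 32.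
- Mitsunobu thioetherification of 28 with 1-phenyl-1H-tetrazole-5-thiol (PPh3, diisopropyl azodicarboxylate) would give the tetrazolyl sulfide F5.
- H2O2/(NH4)6Mo7O24 would oxidise this to the tetrazolyl sulfone F6.
- SeO2 oxidation of 3-methylbut-2-enenitrile would give geometrically defined (E)-3-formylbut-2-enenitrile F7.
- KN(SiMe3)2 with the sulfone and this aldehyde at −78 °C would give 32.

Further compounds
F1 | step 21 | tributyl[(1E,3E,5E)-trienyl]stannane of the ε half (Bu3Sn on C12') | CC1=C[C@H](O[Si](C)(C)C(C)(C)C)CC(C)(C)[C@H]1/C=C/C(C)=C/C=C/[Sn](CCCC)(CCCC)CCCC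
F2 | step 21 | (E)-alkenyl iodide of the C24 half (iodine on C13') | I/C(C)=C/C=C/C=C(C)/C=C/C=C(C)/C=C/[C@]1(O[Si](C)(C)C)C(C)(C)C[C@H](O[Si](C)(C)C)C[C@]1(C)O[Si](C)(C)C
F3 | step 6 | alkynyl 3,5-diol with 6-OSiMe3 and 11-OSiMe2t-Bu | CC(C)(C)[Si](C)(C)OC/C=C(C)/C#C[C@]1(O[Si](C)(C)C)C(C)(C)C[C@H](O)C[C@]1(C)O
F4 | step 6 | alkynyl tetraol | OC/C=C(C)/C#C[C@]1(O)C(C)(C)C[C@H](O)C[C@]1(C)O
F5 | step 18 | 1-phenyltetrazol-5-yl sulfide of 28 | CC1=C[C@H](O[Si](C)(C)C(C)(C)C)CC(C)(C)[C@H]1CSc1nnnn1-c1ccccc1
F6 | step 18 | 1-phenyltetrazol-5-yl sulfone | CC1=C[C@H](O[Si](C)(C)C(C)(C)C)CC(C)(C)[C@H]1CS(=O)(=O)c1nnnn1-c1ccccc1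
F7 | step 18 | (E)-3-formylbut-2-enenitrile | O=C/C(C)=C/C#N
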